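The 1,2‑dioxolane is disconnected across both C–O bonds: ring atoms C3–C4–C5 (numbering from the carboxyl carbon C1) are a cyclopropane into which O2 is inserted between C3 and C5, and the C1–C2 acid arm on C3 is carried as a vinyl group. In one operation a thiyl‑radical chain opens the vinylcyclopropane, captures O2 at C5 and closes the peroxide onto C3, building the ring, both C–O bonds and both quaternary stereocentres. The precursor is a 1‑ethenyl‑1,2‑dimethyl‑2‑alkylcyclopropane from (R)‑citronellal (C7 fixed), with an alkene‑free side chain ending at C10 as a dimethyl acetal. The vinyl group is later oxidised to the acid and C11–C17 added by B‑alkyl Suzuki coupling.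

Key step: step 8

Remark: C10 is carried through the key step as a dimethyl acetal (aldehyde oxidation level) and not as a protected alcohol, which leaves the skeleton of the key‑step precursor and product unchanged, removes a reduction/protection/deprotection/oxidation detour and lets C1 stay a free alcohol until the last step; the four dioxolane diastereomers of step 8 are assumed to be separable by chromatography.

Step 1
Reactants: 1 (R)-citronellal
Product: 2 (4R)-4,8-dimethylnon-7-en-2-ol (C2 epimers)
Conditions: MeMgBr, Et2O, 0 °C; aq NH4Cl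
Reagents that add atoms: methylmagnesium bromide C[Mg]Br
Why: Grignard addition to the unhindered aldehyde supplies the C5 methyl branch; the new carbinol centre is left as a mixture because step 2 removes it, and C7 (β to the carbonyl) cannot epimerise.

Step 2
Reactants: 2 (4R)-4,8-dimethylnon-7-en-2-ol
Product: 3 (4R)-4,8-dimethylnon-7-en-2-one
Conditions: Dess–Martin periodinane, CH2Cl2, 0 °C → rt
Reagents that add atoms: none
Why: Dess–Martin oxidation converts the secondary alcohol into the methyl ketone (C5) without touching the trisubstituted alkene or the β-stereocentre C7.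

Step 3
Reactants: 3 (4R)-4,8-dimethylnon-7-en-2-one
Product: 5 (4R)-7,7-dimethoxy-4-methylheptan-2-one, via keto aldehyde 4 (not isolated)
Conditions: O3, CH2Cl2/MeOH, −78 °C; Me2S, −78 °C → rt; then p-TsOH·H2O (5 mol%), rt; NaHCO3
Reagents that add atoms: methanol CO
Why: Ozonolysis with reductive work-up cleaves the trisubstituted alkene to the C10 aldehyde, and acid-catalysed acetalisation in methanol then protects that aldehyde, which reacts far faster than the methyl ketone, so C10 stays at the aldehyde oxidation level as an alkene-free spectator.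

Step 4
Reactants: 5 (4R)-7,7-dimethoxy-4-methylheptan-2-one
Product: 6 (4R)-7,7-dimethoxy-2,4-dimethylhept-1-ene
Conditions: Ph3PCH3Br, KOtBu, THF, 0 °C → rt
Reagents that add atoms: methyltriphenylphosphonium bromide C[P+](c1ccccc1)(c1ccccc1)c1ccccc1.[Br-]
Why: Wittig methylenation of the unhindered methyl ketone gives the 1,1-disubstituted alkene whose carbons become C5 and C4, the acetal being inert to the ylide.

Step 5
Reactants: 6 (4R)-7,7-dimethoxy-2,4-dimethylhept-1-ene; 7 bromoform
Product: 8 1,1-dibromo-2-[(2R)-5,5-dimethoxy-2-methylpentyl]-2-methylcyclopropane (both ring epimers)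
Conditions: KOtBu, pentane, 0 °C → rt
Reagents that add atoms: none
Why: Dihalocarbene cyclopropanation: dibromocarbene from bromoform and KOtBu adds to the electron-rich 1,1-disubstituted alkene, forming the C3–C4 and C3–C5 ring bonds, and the ring configuration is irrelevant because step 8 destroys it.

Step 6
Reactants: 8 1,1-dibromo-2-[(2R)-5,5-dimethoxy-2-methylpentyl]-2-methylcyclopropane
Product: 10 1-bromo-2-[(2R)-5,5-dimethoxy-2-methylpentyl]-1,2-dimethylcyclopropane (ring stereoisomers), via bromolithium carbenoid 9 (not isolated)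
Conditions: n-BuLi, THF/Et2O/pentane, −105 °C; MeI, −105 → −78 °C
Reagents that add atoms: iodomethane CI
Why: Bromine–lithium exchange gives a 1-bromo-1-lithiocyclopropane carbenoid that persists only at very low temperature and is alkylated by iodomethane (carbenoid alkylation of a gem-dibromocyclopropane), placing the C3 methyl group, either diastereomer being acceptable.

Step 7
Reactants: 10 1-bromo-2-[(2R)-5,5-dimethoxy-2-methylpentyl]-1,2-dimethylcyclopropane; 11 vinyl bromide
Product: 14 1-[(2R)-5,5-dimethoxy-2-methylpentyl]-2-ethenyl-1,2-dimethylcyclopropane (ring stereoisomers), via cyclopropyllithium 12 (not isolated), via cyclopropylzinc chloride 13 (not isolated)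
Conditions: t-BuLi (2.1 equiv), Et2O, −78 °C; ZnCl2, THF, −78 → 0 °C; 11, Pd(PPh3)4 (5 mol%), THF, rt → 45 °C (sealed vessel)
Reagents that add atoms: none
Why: Negishi coupling: bromine–lithium exchange, transmetalation to zinc and coupling with vinyl bromide under zerovalent palladium catalysis attach the vinyl group (C1–C2) to the tertiary cyclopropyl carbon, helped by the high s-character of cyclopropyl–metal bonds and the strain that disfavours β-hydride elimination.

Step 8
Reactants: 14 1-[(2R)-5,5-dimethoxy-2-methylpentyl]-2-ethenyl-1,2-dimethylcyclopropane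
Product: 15 (3R,5R)-3-[(2R)-5,5-dimethoxy-2-methylpentyl]-5-ethenyl-3,5-dimethyl-1,2-dioxolane
Conditions: PhSSPh (0.2 equiv), AIBN (0.1 equiv), O2 (1 atm), MeCN (0.02 M), sunlamp, 0 °C; chromatography on Et3N-treated silica, then preparative HPLC to separate the diastereomers
Reagents that add atoms: dioxygen O=O
Why: Light cleaves PhSSPh to PhS•, which adds to the vinyl terminus C1; the cyclopropylcarbinyl radical at C2 opens the C3–C5 bond toward the fully substituted ring carbon to give the tertiary C5 radical and an allyl sulfide (C2=C3), O2 is captured at C5, the peroxyl radical adds to C3 and the C2 radical so formed expels PhS•, which restores the vinyl group and carries the chain. The closest known reaction type is the thiyl- or selenyl-radical-catalysed oxygenation of vinylcyclopropanes to 3-vinyl-1,2-dioxolanes, applied here to a cyclopropane in which both reacting carbons are quaternary. The 1,2-dioxolane ring closes by 5-exo-trig attack of the peroxyl oxygen on C3, and this mode should prevail over 6-endo attack at C2 because only the exo adduct has a β-C–S bond that fragments fast and irreversibly. C3 is set in this ring closure by a chair-like transition state in which methyl and the larger substituent compete for the pseudo-equatorial position, so only a modest preference for the cis-dimethyl ring is expected, whereas C5 is set by the face on which O2 meets the planar tertiary radical, where the remote C7 centre should give no useful bias. The step needs regioselective ring opening (secured by the tertiary radical available only at C5), chemoselectivity (secured by a side chain without alkenes, whose acetal and ether C–H bonds are too strong for PhS• to abstract) and convergence of all cyclopropane stereoisomers (inherent, since they give the same open-chain radical). The (3R,5R) isomer is therefore expected as one of four diastereomers and must be isolated by chromatography.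

Step 9
Reactants: 15 (3R,5R)-3-[(2R)-5,5-dimethoxy-2-methylpentyl]-5-ethenyl-3,5-dimethyl-1,2-dioxolane
Product: 17 2-[(3S,5R)-5-[(2R)-5,5-dimethoxy-2-methylpentyl]-3,5-dimethyl-1,2-dioxolan-3-yl]ethan-1-ol, via B-alkyl-9-BBN adduct 16 (not isolated)
Conditions: 9-BBN (1.5 equiv), THF, 0 °C → rt; then aq NaOAc, 30% H2O2, 0 °C → rt
Reagents that add atoms: hydrogen peroxide OO
Why: Hydroboration–oxidation: 9-BBN places boron on the terminal vinyl carbon C1 (C3 is quaternary) and buffered H2O2 oxidises the C–B bond to the primary alcohol, conditions that a di-tertiary dialkyl peroxide without ring hydrogens and the acetal should tolerate; the C3 descriptor becomes S only because the CIP priorities change.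

Step 10
Reactants: 17 2-[(3S,5R)-5-[(2R)-5,5-dimethoxy-2-methylpentyl]-3,5-dimethyl-1,2-dioxolan-3-yl]ethan-1-ol
Product: 18 (4R)-5-[(3R,5S)-5-(2-hydroxyethyl)-3,5-dimethyl-1,2-dioxolan-3-yl]-4-methylpentanal
Conditions: p-TsOH·H2O (10 mol%), acetone/H2O, rt
Reagents that add atoms: water O
Why: Acid-catalysed acetal hydrolysis unveils the C10 aldehyde directly, so no redox step is needed, while the di-tertiary peroxide and the remote primary alcohol are inert to dilute acid.

Step 11
Reactants: 18 (4R)-5-[(3R,5S)-5-(2-hydroxyethyl)-3,5-dimethyl-1,2-dioxolan-3-yl]-4-methylpentanal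
Product: 19 2-[(3S,5R)-3,5-dimethyl-5-[(2R)-2-methylhex-5-en-1-yl]-1,2-dioxolan-3-yl]ethan-1-ol
Conditions: Ph3PCH3Br (3 equiv), KOtBu (2.9 equiv), THF, 0 °C → rt
Reagents that add atoms: methyltriphenylphosphonium bromide C[P+](c1ccccc1)(c1ccccc1)c1ccccc1.[Br-]
Why: Wittig methylenation of the aldehyde adds C11 as a terminal alkene; the free hydroxyl is tolerated and the dioxolane, having no ring hydrogens, has no base-induced fragmentation pathway.

Step 12
Reactants: 20 cinnamyl bromide; 21 trimethyl(prop-1-yn-1-yl)silane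
Product: 24 [(1E)-hex-1-en-5-yn-1-yl]benzene, via lithiated silylpropyne 22 (not isolated), via silyl enyne 23 (not isolated)
Conditions: 21, n-BuLi, THF, −78 °C; 20, −78 °C → rt; then MeOH, K2CO3, rt
Reagents that add atoms: none
Why: Propargylic lithiation of the silylpropyne and SN2 alkylation with the primary allylic bromide, followed by methanolysis of the alkynylsilane in the same flask, give the C12–C17 enyne with the E-styrene retained (the silyl group blocks the alkyne terminus and favours propargyl over allenyl attack).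

Step 13
Reactants: 24 [(1E)-hex-1-en-5-yn-1-yl]benzene
Product: 26 [(1E,5E)-6-iodohexa-1,5-dien-1-yl]benzene, via alkenylzirconocene chloride 25 (not isolated)
Conditions: Cp2Zr(H)Cl (1.2 equiv), THF, rt, dark; I2, 0 °C
Reagents that add atoms: iodine II
Why: Hydrozirconation of the terminal alkyne is a syn addition that places zirconium on the terminal carbon and is much faster than addition to the 1,2-disubstituted styrene, and iodinolysis with retention then gives the (E)-alkenyl iodide.

Step 14
Reactants: 19 2-[(3S,5R)-3,5-dimethyl-5-[(2R)-2-methylhex-5-en-1-yl]-1,2-dioxolan-3-yl]ethan-1-ol; 26 [(1E,5E)-6-iodohexa-1,5-dien-1-yl]benzene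
Product: 28 2-[(3S,5R)-3,5-dimethyl-5-[(2R,7E,11E)-2-methyl-12-phenyldodeca-7,11-dien-1-yl]-1,2-dioxolan-3-yl]ethan-1-ol, via bis(9-BBN) adduct 27 (not isolated)
Conditions: 19, 9-BBN (2.5 equiv), THF, 0 °C → rt; then aq K3PO4, 26, PdCl2(dppf) (5 mol%), AsPh3 (5 mol%), DMF, rt
Reagents that add atoms: none
Why: B-alkyl Suzuki–Miyaura coupling: 9-BBN hydroborates the terminal alkene at C11 (a further equivalent is taken up by the hydroxyl as a borinate that is hydrolysed on work-up) and PdCl2(dppf)-catalysed coupling with the (E)-alkenyl iodide forms the C11–C12 bond with retention of geometry at room temperature, mild conditions under which the hindered dialkyl peroxide should persist.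

Step 15
Reactants: 28 2-[(3S,5R)-3,5-dimethyl-5-[(2R,7E,11E)-2-methyl-12-phenyldodeca-7,11-dien-1-yl]-1,2-dioxolan-3-yl]ethan-1-ol
Product: 30 2-[(3R,5R)-3,5-dimethyl-5-[(2R,7E,11E)-2-methyl-12-phenyldodeca-7,11-dien-1-yl]-1,2-dioxolan-3-yl]acetic acid, via aldehyde 29 (not isolated)
Conditions: TEMPO (0.2 equiv), PhI(OAc)2 (2.5 equiv), MeCN/H2O, rt
Reagents that add atoms: water O
Why: Nitroxyl-catalysed oxidation takes the primary alcohol through the aldehyde hydrate to the carboxylic acid, is chemoselective for the alcohol over the two alkenes and the peroxide, and is non-basic so the β-peroxy aldehyde cannot eliminate.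

Compound list
1 | (R)-citronellal, (3R)-3,7-dimethyloct-6-enal | O=CC[C@H](C)CCC=C(C)C | starting material
2 | (4R)-4,8-dimethylnon-7-en-2-ol (C2 epimers) | CC(O)C[C@H](C)CCC=C(C)C | intermediate
3 | (4R)-4,8-dimethylnon-7-en-2-one | CC(=O)C[C@H](C)CCC=C(C)C | intermediate
4 | (4R)-4-methyl-6-oxoheptanal (not isolated) | CC(=O)C[C@H](C)CCC=O | intermediate
5 | (4R)-7,7-dimethoxy-4-methylheptan-2-one | CC(=O)C[C@H](C)CCC(OC)OC | intermediate
6 | (4R)-7,7-dimethoxy-2,4-dimethylhept-1-ene | C=C(C)C[C@H](C)CCC(OC)OC | intermediate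
7 | bromoform | BrC(Br)Br | starting material
8 | 1,1-dibromo-2-[(2R)-5,5-dimethoxy-2-methylpentyl]-2-methylcyclopropane (both ring epimers) | BrC1(Br)CC1(C)C[C@H](C)CCC(OC)OC | intermediate
9 | {1-bromo-2-[(2R)-5,5-dimethoxy-2-methylpentyl]-2-methylcyclopropyl}lithium (not isolated) | [Li]C1(Br)CC1(C)C[C@H](C)CCC(OC)OC | intermediate
10 | 1-bromo-2-[(2R)-5,5-dimethoxy-2-methylpentyl]-1,2-dimethylcyclopropane (ring stereoisomers) | CC1(Br)CC1(C)C[C@H](C)CCC(OC)OC | intermediate
11 | vinyl bromide, bromoethene | C=CBr | starting material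
12 | {2-[(2R)-5,5-dimethoxy-2-methylpentyl]-1,2-dimethylcyclopropyl}lithium (not isolated) | [Li]C1(C)CC1(C)C[C@H](C)CCC(OC)OC | intermediate
13 | chlorido{2-[(2R)-5,5-dimethoxy-2-methylpentyl]-1,2-dimethylcyclopropyl}zinc (not isolated) | Cl[Zn]C1(C)CC1(C)C[C@H](C)CCC(OC)OC | intermediate
14 | 1-[(2R)-5,5-dimethoxy-2-methylpentyl]-2-ethenyl-1,2-dimethylcyclopropane (ring stereoisomers; key-step precursor) | C=CC1(C)CC1(C)C[C@H](C)CCC(OC)OC | intermediate
15 | (3R,5R)-3-[(2R)-5,5-dimethoxy-2-methylpentyl]-5-ethenyl-3,5-dimethyl-1,2-dioxolane (key-step product) | C=C[C@@]1(C)C[C@@](C)(C[C@H](C)CCC(OC)OC)OO1 | intermediate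
16 | 9-{2-[(3S,5R)-5-[(2R)-5,5-dimethoxy-2-methylpentyl]-3,5-dimethyl-1,2-dioxolan-3-yl]ethyl}-9-borabicyclo[3.3.1]nonane (not isolated) | B1(CC[C@@]3(C)C[C@@](C)(C[C@H](C)CCC(OC)OC)OO3)C2CCCC1CCC2 | intermediate
17 | 2-[(3S,5R)-5-[(2R)-5,5-dimethoxy-2-methylpentyl]-3,5-dimethyl-1,2-dioxolan-3-yl]ethan-1-ol | OCC[C@@]1(C)C[C@@](C)(C[C@H](C)CCC(OC)OC)OO1 | intermediate
18 | (4R)-5-[(3R,5S)-5-(2-hydroxyethyl)-3,5-dimethyl-1,2-dioxolan-3-yl]-4-methylpentanal | OCC[C@@]1(C)C[C@@](C)(C[C@H](C)CCC=O)OO1 | intermediate
19 | 2-[(3S,5R)-3,5-dimethyl-5-[(2R)-2-methylhex-5-en-1-yl]-1,2-dioxolan-3-yl]ethan-1-ol | OCC[C@@]1(C)C[C@@](C)(C[C@H](C)CCC=C)OO1 | intermediate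
20 | cinnamyl bromide, [(1E)-3-bromoprop-1-en-1-yl]benzene | BrC/C=C/c1ccccc1 | starting material
21 | trimethyl(prop-1-yn-1-yl)silane | CC#C[Si](C)(C)C | starting material
22 | [3-(trimethylsilyl)prop-2-yn-1-yl]lithium (not isolated) | [Li]CC#C[Si](C)(C)C | intermediate
23 | trimethyl[(5E)-6-phenylhex-5-en-1-yn-1-yl]silane (not isolated) | C[Si](C)(C)C#CCC/C=C/c1ccccc1 | intermediate
24 | [(1E)-hex-1-en-5-yn-1-yl]benzene | C#CCC/C=C/c1ccccc1 | intermediate
25 | chloridobis(cyclopentadienyl)[(1E,5E)-6-phenylhexa-1,5-dien-1-yl]zirconium (not isolated) | Cl[Zr](/C=C/CC/C=C/c1ccccc1)(C1C=CC=C1)C1C=CC=C1 | intermediate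
26 | [(1E,5E)-6-iodohexa-1,5-dien-1-yl]benzene | I/C=C/CC/C=C/c1ccccc1 | intermediate
27 | 9-{2-[(3S,5R)-5-[(2R)-6-(9-borabicyclo[3.3.1]nonan-9-yl)-2-methylhexyl]-3,5-dimethyl-1,2-dioxolan-3-yl]ethoxy}-9-borabicyclo[3.3.1]nonane (not isolated) | B1(OCC[C@@]3(C)C[C@@](C)(C[C@H](C)CCCCB4C5CCCC4CCC5)OO3)C2CCCC1CCC2 | intermediate
28 | 2-[(3S,5R)-3,5-dimethyl-5-[(2R,7E,11E)-2-methyl-12-phenyldodeca-7,11-dien-1-yl]-1,2-dioxolan-3-yl]ethan-1-ol | OCC[C@@]1(C)C[C@@](C)(C[C@H](C)CCCC/C=C/CC/C=C/c2ccccc2)OO1 | intermediate
29 | 2-[(3R,5R)-3,5-dimethyl-5-[(2R,7E,11E)-2-methyl-12-phenyldodeca-7,11-dien-1-yl]-1,2-dioxolan-3-yl]acetaldehyde (not isolated) | O=CC[C@@]1(C)C[C@@](C)(C[C@H](C)CCCC/C=C/CC/C=C/c2ccccc2)OO1 | intermediate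
30 | 2-[(3R,5R)-3,5-dimethyl-5-[(2R,7E,11E)-2-methyl-12-phenyldodeca-7,11-dien-1-yl]-1,2-dioxolan-3-yl]acetic acid | OC(=O)C[C@@]1(C)C[C@@](C)(C[C@H](C)CCCC/C=C/CC/C=C/c2ccccc2)OO1 | target

Total step count: 15 (13 on the main line, 2 for iodide 26).
Longest linear sequence: 13 steps (steps 1–11, 14 and 15).

Steps most likely to fail

Step 8 (key step). The peroxyl radical may close in the 6-endo mode or be intercepted before it cyclises, giving hydroperoxides and oligomeric peroxides. The two C–O bonds may also form with so little facial discrimination that the wanted isomer is a small share of four. The fallback builds the ring by polar bond formation (hydroperoxysilylation, then intramolecular oxa-Michael addition); it sets out from alkene 6 and returns at alcohol 17. Alkene 6 is deprotonated at its allylic methyl group (n-BuLi/KOtBu, hexane/THF, −78 → −40 °C) and borylated with 2-isopropoxy-4,4,5,5-tetramethyl-1,3,2-dioxaborolane to give the allylboronate F1. Suzuki–Miyaura coupling (Pd(PPh3)4, K3PO4, THF/H2O, 50 °C) with methyl (2Z)-3-iodobut-2-enoate F2 (from methyl but-2-ynoate, NaI, AcOH) gives the skipped dienoate F3. Mukaiyama–Isayama hydroperoxysilylation (Co(thd)2 with thd = 2,2,6,6-tetramethylheptane-3,5-dionate, O2, Et3SiH, 1,2-dichloroethane, rt) attacks the electron-rich 1,1-disubstituted alkene and leaves the enoate, giving the tertiary triethylsilyl peroxide F4. Fluoride (Bu4NF, THF, 0 °C, followed by Et2NH in CF3CH2OH if closure is slow) removes the silyl group, and the peroxide oxygen adds 5-exo to the enoate to give the dioxolane methyl ester F5 after separation of isomers. LiBH4 (THF, 0 °C) reduces the ester to 17. This route secures ring construction but not stereocontrol at C3 and C5, so isomers are again separated.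

Step 7. Transmetalation and reductive elimination at the congested tertiary cyclopropyl centre may be slow, so that the organozinc is protonated or homocoupled instead of vinylated. The fallback replaces cross-coupling by carbonyl olefination; it sets out from bromide 10 and returns at 14. Bromine–lithium exchange as in step 7 gives cyclopropyllithium 12, which is formylated with DMF (Et2O, −78 → 0 °C) to the cyclopropanecarbaldehyde F6. Wittig methylenation (Ph3PCH3Br, KOtBu, THF, 0 °C) then gives 14.

Step 14. Zerovalent palladium or the phosphine may reduce the O–O bond, or protodeboronation and β-hydride elimination may outrun the sp3–sp2 coupling. The fallback is a metal-free Julia–Kocienski olefination that forms C12=C13 instead of the C11–C12 bond; it sets out from hydroxy aldehyde 18 and returns at 28. Wittig reaction of 18 with (triphenylphosphoranylidene)acetaldehyde (toluene, 50 °C) gives the (E)-enal F7, and conjugate transfer hydrogenation with Hantzsch ester and catalytic dibenzylammonium trifluoroacetate (THF, rt) gives the saturated C12 aldehyde F8. The sulfone partner comes from cinnamyl bromide 20: alkylation of the lithium enolate of tert-butyl acetate (LiN(i-Pr)2, THF, −78 °C) gives the ester F9, LiAlH4 reduction gives the alcohol F10, Mitsunobu reaction with 1-phenyl-1H-tetrazole-5-thiol (PPh3, diisopropyl azodicarboxylate) gives the sulfide F11, and oxidation ((NH4)6Mo7O24, H2O2, EtOH) gives the sulfone F12. Deprotonation of F12 with KN(SiMe3)2 (DME, −60 °C, 2.2 equiv to allow for the free hydroxyl) and addition of F8 should give the (E)-alkene 28.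

Further compounds
F1 | step 8 | 2-[(4R)-7,7-dimethoxy-4-methyl-2-methylideneheptyl]-4,4,5,5-tetramethyl-1,3,2-dioxaborolane | C=C(CB1OC(C)(C)C(C)(C)O1)C[C@H](C)CCC(OC)OC
F2 | step 8 | methyl (2Z)-3-iodobut-2-enoate | C/C(I)=C/C(=O)OC
F3 | step 8 | methyl (2Z,7R)-10,10-dimethoxy-3,7-dimethyl-5-methylidenedec-2-enoate | COC(=O)/C=C(/C)CC(=C)C[C@H](C)CCC(OC)OC
F4 | step 8 | methyl (2Z,7R)-10,10-dimethoxy-3,5,7-trimethyl-5-[(triethylsilyl)peroxy]dec-2-enoate (C5 epimers) | COC(=O)/C=C(/C)CC(C)(OO[Si](CC)(CC)CC)C[C@H](C)CCC(OC)OC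
F5 | step 8 | methyl 2-[(3R,5R)-5-[(2R)-5,5-dimethoxy-2-methylpentyl]-3,5-dimethyl-1,2-dioxolan-3-yl]acetate | COC(=O)C[C@@]1(C)C[C@@](C)(C[C@H](C)CCC(OC)OC)OO1
F6 | step 7 | 2-[(2R)-5,5-dimethoxy-2-methylpentyl]-1,2-dimethylcyclopropane-1-carbaldehyde (ring stereoisomers) | O=CC1(C)CC1(C)C[C@H](C)CCC(OC)OC
F7 | step 14 | (2E,6R)-7-[(3R,5S)-5-(2-hydroxyethyl)-3,5-dimethyl-1,2-dioxolan-3-yl]-6-methylhept-2-enal | OCC[C@@]1(C)C[C@@](C)(C[C@H](C)CC/C=C/C=O)OO1
F8 | step 14 | (6R)-7-[(3R,5S)-5-(2-hydroxyethyl)-3,5-dimethyl-1,2-dioxolan-3-yl]-6-methylheptanal | OCC[C@@]1(C)C[C@@](C)(C[C@H](C)CCCCC=O)OO1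
F9 | step 14 | tert-butyl (4E)-5-phenylpent-4-enoate | CC(C)(C)OC(=O)CC/C=C/c1ccccc1
F10 | step 14 | (4E)-5-phenylpent-4-en-1-ol | OCCC/C=C/c1ccccc1
F11 | step 14 | 1-phenyl-5-{[(4E)-5-phenylpent-4-en-1-yl]sulfanyl}-1H-tetrazole | C(CC/C=C/c1ccccc1)Sc1nnnn1-c1ccccc1
F12 | step 14 | 1-phenyl-5-{[(4E)-5-phenylpent-4-en-1-yl]sulfonyl}-1H-tetrazole | O=S(=O)(CCC/C=C/c1ccccc1)c1nnnn1-c1ccccc1
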